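Everything rests on cutting the carbocycle of the chromanone at C4a–C5 and C8–C8a. Ring atoms O1, C2, C3, C4, C4a and C8a are supplied by a cis-2,3-dimethyl-2,3-dihydropyran-4-one whose own enol-ether double bond becomes C4a=C8a and whose α-carbon bears bromine; the remaining arene carbons C5–C8, the prenyl group, O5 and O7 come from a prenylated acetoacetate as its 1,3-bis(silyloxy)-1-methoxydiene. One polar [4+2] benzannulation joins the two and, by loss of HBr, methanol and the silyl groups, gives the fully substituted phloroglucinol ring with both stereocentres intact and C8 as the only open position, where the side chain is attached last by carbene catalysis.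

Key step: step 8

Remarks on the chemistry:
(a) The target is read as methyl (3R)-3-[(2R,3S)-5,7-dihydroxy-2,3-dimethyl-6-(3-methylbut-2-enyl)-4-oxochroman-8-yl]hexanoate; the 2R,3S pair places the two ring methyl groups cis.
(b) Assumption: in the two catalyst-controlled steps (3 and 9) the catalyst antipode named is the one expected to give the stated configuration; if the sense proves opposite, the other antipode is used.
(c) The key-step partners are kept as bromide 8 and bis(trimethylsilyl) diene 13. A β-alkoxy enone is too weak a dienophile for a thermal cycloaddition, so 8 is engaged as its O-silylated oxocarbenium ion. The cycloaddition places H-8a and Br cis, so loss of HBr is deferred until it is the aromatising event. Bromine is retained because it blocks enolisation at C4a and carries the oxidation level of the arene.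

Step 1
Reactants: 1 propanoyl chloride; 2 ethyl vinyl ether
Product: 3 (E)-1-ethoxypent-1-en-3-one
Conditions: 2 (3 equiv), neat, 0 °C → rt; then Et3N, Et2O, 0 °C → rt
Reagents that add atoms: none
Why: Acylation of the electron-rich enol ether gives a β-chloro-β-ethoxy ketone, from which Et3N removes HCl to leave the conjugated E-configured vinylogous ester (addition–elimination acylation of an enol ether); the amine is added only after the acylation so that ketene formation from 1 is avoided.

Step 2
Reactants: 3 (E)-1-ethoxypent-1-en-3-one
Product: 4 (1E,3Z)-1-ethoxy-3-(triethylsilyloxy)penta-1,3-diene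
Conditions: Et3SiOTf, Et3N, Et2O, 0 °C
Reagents that add atoms: triethylsilyl trifluoromethanesulfonate CC[Si](CC)(CC)OS(=O)(=O)C(F)(F)F
Why: Soft enolisation of the ethyl ketone with a silyl triflate and Et3N gives the silyl dienol ether (O-silylation), the Z enol ether being expected for an ethyl ketone and being the geometry that later places the two methyl groups cis.

Step 3
Reactants: 4 (1E,3Z)-1-ethoxy-3-(triethylsilyloxy)penta-1,3-diene; 5 acetaldehyde
Product: 7 (2R,3S)-2,3-dimethyl-2,3-dihydro-4H-pyran-4-one, via ethoxy silyloxy dihydropyran cycloadduct 6 (not isolated)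
Conditions: CrCl(L*) (3 mol %; trivalent chromium; L* = dianion of the Schiff base of 3-(1-adamantyl)-2-hydroxy-5-methylbenzaldehyde and (1S,2R)-1-aminoindan-2-ol), 4 Å MS, 5 (3 equiv), t-BuOMe, 0 °C → rt; then TFA (cat.), CH2Cl2, 0 °C
Reagents that add atoms: none
Why: Catalytic asymmetric hetero-Diels–Alder reaction in which the chiral chromium Lewis acid binds acetaldehyde and exposes one face, endo addition to the Z-configured diene terminus makes C2 and C3 cis so that both centres (2R,3S) are set under catalyst control, and TFA then expels ethanol and the silyl group from the cycloadduct to give the enone.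

Step 4
Reactants: 7 (2R,3S)-2,3-dimethyl-2,3-dihydro-4H-pyran-4-one
Product: 8 (2R,3S)-5-bromo-2,3-dimethyl-2,3-dihydro-4H-pyran-4-one
Conditions: Br2 (1.0 equiv), CH2Cl2, −78 °C; then Et3N (1.2 equiv), −78 → 0 °C
Reagents that add atoms: bromine BrBr
Why: α-Halogenation of a vinylogous ester, in which Br2 adds to the enol-ether double bond and Et3N removes the acidic C5 hydrogen with loss of the anomeric bromide (E1cB), leaving bromine at C5; low temperature and a small excess of amine keep the epimerisable C3 intact.

Step 5
Reactants: 9 methyl acetoacetate; 10 1-bromo-3-methylbut-2-ene (prenyl bromide)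
Product: 11 methyl 2-acetyl-5-methylhex-4-enoate (racemic)
Conditions: NaH (1.0 equiv), THF, 0 °C; 10 (0.95 equiv), 0 °C → rt
Reagents that add atoms: none
Why: SN2 C-alkylation of the sodium enolate of the β-keto ester by the allylic bromide, run with a slight deficit of 10 to suppress double alkylation.

Step 6
Reactants: 11 methyl 2-acetyl-5-methylhex-4-enoate
Product: 12 methyl 2-(3-methylbut-2-enyl)-3-(trimethylsilyloxy)but-2-enoate (E/Z mixture)
Conditions: Me3SiCl, Et3N, toluene, rt
Reagents that add atoms: chlorotrimethylsilane C[Si](C)(C)Cl
Why: O-Silylation of the enol form of the β-keto ester at the ketone oxygen (silyl enol ether formation), which masks the acidic α-hydrogen so that the next base acts at the methyl group.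

Step 7
Reactants: 12 methyl 2-(3-methylbut-2-enyl)-3-(trimethylsilyloxy)but-2-enoate
Product: 13 1-methoxy-2-(3-methylbut-2-enyl)-1,3-bis(trimethylsilyloxy)buta-1,3-diene
Conditions: LiN(i-Pr)2, THF, −78 °C; then Me3SiCl, −78 °C → rt
Reagents that add atoms: chlorotrimethylsilane C[Si](C)(C)Cl
Why: Kinetic γ-deprotonation of the β-silyloxy enoate at its methyl group gives the ester dienolate, which Me3SiCl traps on oxygen to give the 1,3-bis(silyloxy)diene (the two-stage silylation used for 2-alkyl 1,3-bis(silyloxy)-1-methoxybutadienes).

Step 8
Reactants: 8 (2R,3S)-5-bromo-2,3-dimethyl-2,3-dihydro-4H-pyran-4-one; 13 1-methoxy-2-(3-methylbut-2-enyl)-1,3-bis(trimethylsilyloxy)buta-1,3-diene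
Product: 16 (2R,3S)-5,7-dihydroxy-2,3-dimethyl-6-(3-methylbut-2-enyl)chroman-4-one, via bromo ketal cycloadduct 14 (not isolated), via bis(trimethylsilyl) ether 15 (not isolated)
Conditions: 13 (2 equiv), Tf2NH (10 mol %, forms Me3SiNTf2 in the flask), CH2Cl2, −78 → 0 °C; then Et3N (3 equiv), 0 °C → rt; then aq. citric acid, THF, 0 °C
Reagents that add atoms: none
Why: Proposed new method: Me3SiNTf2 silylates the carbonyl oxygen of 8 to give a 4-silyloxy oxocarbenium ion whose C6 accepts the CH2 terminus of 13 (Mukaiyama–Michael addition, bond C8–C8a), and the α-bromo enol silane thus formed closes onto the O-silylated ester carbon, a dialkoxycarbenium centre, in a 6-(enolexo)-exo-trig ring closure (bond C4a–C5), so that the carbocycle arises by a stepwise polar [4+2] in which an open Michael adduct is not a dead end because re-silylation of its ester oxygen regenerates the same cation. The closest known reaction types are the cycloaddition–aromatisation of 1,3-dioxygenated silyloxydienes with halo-enones and haloquinones to resorcinols, silyl-triflate-promoted additions of the same dienes to pyranones and chromones, and silyl-Lewis-acid-catalysed stepwise [4+2] reactions of silyloxydienes with hindered enones. Regiochemistry follows from matched polarity, since the most nucleophilic diene carbon can attack only C6, the β-carbon of the vinylogous ester and the one that bears no bromine, while the prenyl group on the central diene carbon makes the competing [3+3] aldol mode unable to aromatise. Aromatisation is staged: the mixed silyl methyl ketal at C5 ionises and, with loss of a proton from C8, gives methanol and a 4a-bromo-4a,8a-dihydro arene (a bis(silyloxy)cyclohexa-1,3-diene), from which Et3N removes HBr across C4a–C8a in a step that is itself the aromatisation and therefore needs neither an acidic hydrogen nor an anti arrangement of H and Br, and mild acid then frees the two phenols. Bromide is lost in preference to the ring oxygen because O1 could only leave through an enolate at C8 or C4a, and neither can form while C7 remains a silyl enol ether and C4a carries bromine in place of hydrogen. No stereocentre is created and C2 and C3 are spectators, the only risk to C3 being amine-induced enolisation, which is limited by cold, brief exposure to Et3N.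

Step 9
Reactants: 16 (2R,3S)-5,7-dihydroxy-2,3-dimethyl-6-(3-methylbut-2-enyl)chroman-4-one; 17 (E)-hex-2-enal
Product: 19 methyl (3R)-3-[(2R,3S)-5,7-dihydroxy-2,3-dimethyl-6-(3-methylbut-2-enyl)-4-oxochroman-8-yl]hexanoate, via propyl dihydrocoumarin lactone 18 (not isolated)
Conditions: 17 (1.5 equiv), (5aS,10bR)-2-mesityl-5a,10b-dihydro-4H,6H-indeno[2,1-b][1,2,4]triazolo[4,3-d][1,4]oxazin-2-ium chloride (10 mol %), i-Pr2NEt (20 mol %), 3,3',5,5'-tetra-tert-butyl-4,4'-diphenoquinone (1.2 equiv), 4 Å MS, toluene, rt; then MeOH, rt
Reagents that add atoms: methanol CO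
Why: Oxidation of the carbene–enal adduct gives the α,β-unsaturated acyl azolium, which the free non-chelated 7-OH engages and which then delivers its β-carbon to C8, the only unsubstituted ring carbon (acyl azolium annulation of the Coates–Claisen type), the chiral triazolium framework shielding one face so that the propyl-bearing centre is set R under catalyst control; lactonisation onto O7 releases the carbene and methanol then opens the aryl ester lactone to the methyl ester without touching C2 or C3.

Compound list
1 | propanoyl chloride | CCC(=O)Cl | starting material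
2 | ethyl vinyl ether | CCOC=C | starting material
3 | (E)-1-ethoxypent-1-en-3-one | CCO/C=C/C(=O)CC | intermediate
4 | (1E,3Z)-1-ethoxy-3-(triethylsilyloxy)penta-1,3-diene | CCO/C=C/C(=C/C)O[Si](CC)(CC)CC | intermediate
5 | acetaldehyde | CC=O | starting material
6 | (2R,3S)-6-ethoxy-2,3-dimethyl-4-(triethylsilyloxy)-3,6-dihydro-2H-pyran (acetal carbon C6 not defined, lost on elimination) | CCOC1O[C@H](C)[C@H](C)C(O[Si](CC)(CC)CC)=C1 | intermediate (not isolated)
7 | (2R,3S)-2,3-dimethyl-2,3-dihydro-4H-pyran-4-one | C1=CO[C@H](C)[C@H](C)C1=O | intermediate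
8 | (2R,3S)-5-bromo-2,3-dimethyl-2,3-dihydro-4H-pyran-4-one | BrC1=CO[C@H](C)[C@H](C)C1=O | intermediate (key-step precursor)
9 | methyl acetoacetate | COC(=O)CC(C)=O | starting material
10 | 1-bromo-3-methylbut-2-ene (prenyl bromide) | CC(C)=CCBr | starting material
11 | methyl 2-acetyl-5-methylhex-4-enoate (racemic) | COC(=O)C(CC=C(C)C)C(C)=O | intermediate
12 | methyl 2-(3-methylbut-2-enyl)-3-(trimethylsilyloxy)but-2-enoate (E/Z mixture) | COC(=O)C(CC=C(C)C)=C(C)O[Si](C)(C)C | intermediate
13 | 1-methoxy-2-(3-methylbut-2-enyl)-1,3-bis(trimethylsilyloxy)buta-1,3-diene | COC(O[Si](C)(C)C)=C(CC=C(C)C)C(=C)O[Si](C)(C)C | intermediate (key-step precursor)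
14 | (2R,3S)-4a-bromo-5-methoxy-2,3-dimethyl-6-(3-methylbut-2-enyl)-5,7-bis(trimethylsilyloxy)-2,3,4a,5,8,8a-hexahydro-4H-chromen-4-one (transient centres C4a, C5, C8a not defined) | C1C(O[Si](C)(C)C)=C(CC=C(C)C)C(OC)(O[Si](C)(C)C)C2(Br)C1O[C@H](C)[C@H](C)C2=O | intermediate (not isolated)
15 | (2R,3S)-2,3-dimethyl-6-(3-methylbut-2-enyl)-5,7-bis(trimethylsilyloxy)chroman-4-one | c1c(O[Si](C)(C)C)c(CC=C(C)C)c(O[Si](C)(C)C)c2c1O[C@H](C)[C@H](C)C2=O | intermediate (not isolated)
16 | (2R,3S)-5,7-dihydroxy-2,3-dimethyl-6-(3-methylbut-2-enyl)chroman-4-one | c1c(O)c(CC=C(C)C)c(O)c2c1O[C@H](C)[C@H](C)C2=O | intermediate (key-step product)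
17 | (E)-hex-2-enal | CCC/C=C/C=O | starting material
18 | (2R,3S,10R)-5-hydroxy-2,3-dimethyl-6-(3-methylbut-2-enyl)-10-propyl-2,3,9,10-tetrahydro-4H,8H-pyrano[2,3-f]chromene-4,8-dione (lactone from O7 to C8) | CCC[C@@H]1CC(=O)Oc2c1c3O[C@H](C)[C@H](C)C(=O)c3c(O)c2CC=C(C)C | intermediate (not isolated)
19 | methyl (3R)-3-[(2R,3S)-5,7-dihydroxy-2,3-dimethyl-6-(3-methylbut-2-enyl)-4-oxochroman-8-yl]hexanoate | CCC[C@H](CC(=O)OC)c1c(O)c(CC=C(C)C)c(O)c2c1O[C@H](C)[C@H](C)C2=O | target

Total step count: 9. Longest linear sequence: 6 steps (1, 2, 3, 4, 8, 9).

Steps most likely to fail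

Step 8. The reaction may stop after the first C–C bond at the open Michael adduct, aromatisation may proceed by ring opening with loss of the ring oxygen, or C3 may epimerise under the amine. The fallback builds the chromanone on a preformed arene by known reactions; it sets out from prenyl bromide 10 and returns at 16. Friedel–Crafts acylation of phloroglucinol with (E)-2-methylbut-2-enoyl chloride (AlCl3, PhNO2, low temperature, stopped at the open enone) should give (E)-2-methyl-1-(2,4,6-trihydroxyphenyl)but-2-en-1-one F1. Mono-C-prenylation with 10 (aq. KOH, 0 °C; the two free ring positions are equivalent) should give (E)-2-methyl-1-[2,4,6-trihydroxy-3-(3-methylbut-2-enyl)phenyl]but-2-en-1-one F2. A cinchona-alkaloid-catalysed intramolecular oxa-Michael addition (quinine or quinidine, whichever gives 2R,3S), a reaction type known to give cis-2,3-dimethylchromanones by kinetic protonation, should then close the heterocycle. Closure is expected mainly through the less hindered phenol next to the ring C–H, which gives 16; the 8-prenyl isomer and any racemic chromanone formed under base would be removed by chromatography.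

Step 9. The acylated phloroglucinol ring may be too weak a nucleophile for the acyl azolium, facial selectivity may be poor with an aliphatic enal, or the base may epimerise C3. The fallback gives up catalyst control at the new centre; it sets out from 16 and returns at 18. Butanal and Meldrum's acid (cat. pyrrolidinium acetate, MeCN, rt → 50 °C) should form 5-butylidene-2,2-dimethyl-1,3-dioxane-4,6-dione F3 in the flask. Friedel–Crafts-type Michael addition of C8 of 16 should give the adduct 5-{1-[(2R,3S)-5,7-dihydroxy-2,3-dimethyl-6-(3-methylbut-2-enyl)-4-oxochroman-8-yl]butyl}-2,2-dimethyl-1,3-dioxane-4,6-dione F4, which lactonises onto O7 with loss of acetone and CO2. This gives lactone 18 together with its epimer at the propyl-bearing carbon, the (2R,3S,10S)-lactone F5; the two would be separated by preparative HPLC, and 18 is then opened with methanol as in the second stage of step 9.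

Step 3. Enantio- or endo-selectivity may be modest with the small aldehyde, and the volatile product may be lost on isolation. The fallback sets the two centres by an aldol reaction; it sets out from 3 and 5 and returns at 7. The Z-boron enolate of 3 (diisopinocampheylboron triflate of the antipode that gives the 4S,5R aldol, i-Pr2NEt, CH2Cl2, −78 °C) should add to 5 to give, after oxidative work-up, the syn aldol (1E,4S,5R)-1-ethoxy-5-hydroxy-4-methylhex-1-en-3-one F6. Acid (TFA cat., CH2Cl2) should then close it by oxa-Michael addition and loss of ethanol to 7, the syn aldol mapping onto the cis-2,3-dimethyl ring.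

Further compounds
F1 | step 8 | (E)-2-methyl-1-(2,4,6-trihydroxyphenyl)but-2-en-1-one | C/C=C(\C)C(=O)c1c(O)cc(O)cc1O
F2 | step 8 | (E)-2-methyl-1-[2,4,6-trihydroxy-3-(3-methylbut-2-enyl)phenyl]but-2-en-1-one | C/C=C(\C)C(=O)c1c(O)cc(O)c(CC=C(C)C)c1O
F3 | step 9 | 5-butylidene-2,2-dimethyl-1,3-dioxane-4,6-dione | CCCC=C1C(=O)OC(C)(C)OC1=O
F4 | step 9 | 5-{1-[(2R,3S)-5,7-dihydroxy-2,3-dimethyl-6-(3-methylbut-2-enyl)-4-oxochroman-8-yl]butyl}-2,2-dimethyl-1,3-dioxane-4,6-dione (both epimers at the butyl carbon) | CCCC(C1C(=O)OC(C)(C)OC1=O)c1c(O)c(CC=C(C)C)c(O)c2c1O[C@H](C)[C@H](C)C2=O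
F5 | step 9 | (2R,3S,10S)-5-hydroxy-2,3-dimethyl-6-(3-methylbut-2-enyl)-10-propyl-2,3,9,10-tetrahydro-4H,8H-pyrano[2,3-f]chromene-4,8-dione | CCC[C@H]1CC(=O)Oc2c1c3O[C@H](C)[C@H](C)C(=O)c3c(O)c2CC=C(C)C
F6 | step 3 | (1E,4S,5R)-1-ethoxy-5-hydroxy-4-methylhex-1-en-3-one | O[C@H](C)[C@H](C)C(=O)/C=C/OCC
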